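**Retrosynthetic overview**
1. 12 ⇒ 11: the catechol is freed last from its acetonide. No ring of the target is built, because both arenes are bought. The only ring made is the temporary dioxole ring, closed in step 1 and opened in step 5.
2. 11 ⇒ 8: the carboxylic acid comes from a convertible 4-methoxyanilide by N-Boc activation and LiOOH cleavage.
3. 8 ⇒ 4 + 5 + 6: catalytic enantioselective Passerini three-component reaction. The isocyanide carbon acts as a carboxyl (carbamoyl) anion equivalent and attacks the aldehyde carbon. One step makes the C1–C2 bond, the ferulate ester and the (R) centre.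
4. 4 ⇒ 1: acetonide formation, then partial ester reduction.

Assumption: 1, 5 and 6 are bought as such, and whichever phosphoric acid enantiomer gives (R)-8 is taken; the sense of induction must be checked on the first run (chiral HPLC, correlation with natural material), and both enantiomers of the catalyst are equally available.

**Step 1**
Reactants: 1 methyl 2-(3,4-dihydroxyphenyl)acetate
Product: 2 methyl 2-(2,2-dimethyl-1,3-benzodioxol-5-yl)acetate
Conditions: 2,2-dimethoxypropane (3 equiv), p-toluenesulfonic acid monohydrate (5 mol%), toluene, reflux through a Soxhlet thimble of 4 Å molecular sieves, 4 h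
Reagents that add atoms: 2,2-dimethoxypropane, COC(C)(C)OC
Why: Acid-catalysed transketalisation (catechol acetonide formation) is driven to completion by trapping the released methanol on the sieves, the ester side chain offers no hydroxyl for a competing oxa-Pictet–Spengler closure, and no stereocentre is involved.

**Step 2**
Reactants: 2 methyl 2-(2,2-dimethyl-1,3-benzodioxol-5-yl)acetate
Product: 4 2-(2,2-dimethyl-1,3-benzodioxol-5-yl)acetaldehyde, via aluminium hemiacetal 3 (not isolated)
Conditions: iBu2AlH (1.05 equiv, 1 M in toluene), CH2Cl2, −78 °C, 1 h; Na2SO4·10H2O, −78 °C to rt, filter; used crude the same day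
Reagents that add atoms: iBu2AlH (diisobutylaluminium hydride), CC(C)C[AlH]CC(C)C (atoms kept only in 3)
Why: Partial ester reduction with iBu2AlH works because the tetrahedral aluminium hemiacetal 3 is stable at −78 °C and collapses to the aldehyde only on the near-neutral hydrate quench, which also spares the ketal and avoids aldol self-condensation of the enolisable arylacetaldehyde, and no stereocentre of the target is set here.

**Step 3 (key step)**
Reactants: 4 2-(2,2-dimethyl-1,3-benzodioxol-5-yl)acetaldehyde; 5 (E)-ferulic acid; 6 4-methoxyphenyl isocyanide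
Product: 8 (2R)-3-(2,2-dimethyl-1,3-benzodioxol-5-yl)-1-(4-methoxyanilino)-1-oxopropan-2-yl (E)-3-(4-hydroxy-3-methoxyphenyl)prop-2-enoate, via acyl imidate 7 (not isolated)
Conditions: 4 (1.0 equiv), 5 (1.2 equiv, fine suspension), 3,3'-bis(2,4,6-triisopropylphenyl)-1,1'-binaphthalene-2,2'-diyl hydrogen phosphate (10 mol%, enantiomer giving (R)-8), 4 Å molecular sieves, CH2Cl2 (0.1 M), 0 °C; 6 (1.2 equiv) added by syringe pump over 6 h, then 36 h; recrystallise 8 (EtOAc/heptane) to raise the ee
Reagents that add atoms: none
Why: Catalytic enantioselective Passerini three-component reaction, in which the divalent isocyanide carbon of 6 acts as a carboxyl (carbamoyl) anion equivalent and attacks the aldehyde carbon of 4 inside the hydrogen-bonded phosphoric acid–ferulic acid–aldehyde assembly that shields one aldehyde face and so sets C2 as (R), after which ferulate traps the nitrilium ion to give 7 and a stereoretentive Mumm acyl shift onto the new hydroxyl delivers ester 8.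

**Step 4**
Reactants: 8 (2R)-3-(2,2-dimethyl-1,3-benzodioxol-5-yl)-1-(4-methoxyanilino)-1-oxopropan-2-yl (E)-ferulate
Product: 11 (2R)-3-(2,2-dimethyl-1,3-benzodioxol-5-yl)-2-{[(E)-3-(4-hydroxy-3-methoxyphenyl)prop-2-enoyl]oxy}propanoic acid, via bis-Boc imide 9 (not isolated), via peroxy acid 10 (not isolated)
Conditions: Boc2O (2.3 equiv), 4-(dimethylamino)pyridine (0.2 equiv), THF, rt, 3 h; then 0 °C, H2O, 30% H2O2 (8 equiv), LiOH·H2O (4 equiv), 45 min; aq. Na2SO3; 1 M HCl to pH 3 at 0 °C; acid/base extraction
Reagents that add atoms: di-tert-butyl dicarbonate, CC(C)(C)OC(=O)OC(=O)OC(C)(C)C (atoms kept only in 9); hydrogen peroxide, OO (peroxy oxygens of 10, carboxyl OH oxygen of 11)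
Why: Grieco-type amide activation followed by Evans-type LiOOH cleavage, in which Boc2O and 4-(dimethylamino)pyridine turn the anilide N–H into a twisted, highly electrophilic N-acyl carbamate (capping the phenol in passing), hydroperoxide attacks this acyl carbon and the aryl carbonate quickly at 0 °C while the ferulate ester, strongly deactivated by conjugation with its freed para-phenoxide and flanked by the new carboxylate, is left alone, sulfite reduces peroxy acid 10 to 11, and the weakly basic medium keeps C2 (R).

**Step 5**
Reactants: 11 (2R)-3-(2,2-dimethyl-1,3-benzodioxol-5-yl)-2-{[(E)-feruloyl]oxy}propanoic acid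
Product: 12 (2R)-3-(3,4-dihydroxyphenyl)-2-{[(E)-3-(4-hydroxy-3-methoxyphenyl)prop-2-enoyl]oxy}propanoic acid (target)
Conditions: CF3CO2H/H2O 95:5, argon, dark, 0 °C to rt, 1 h; evaporate; C18 chromatography (H2O/MeCN, 0.1% HCO2H)
Reagents that add atoms: none
Why: Acid hydrolysis of the isopropylidene ketal (the standard release of acetonide-protected catechols) gives the catechol and volatile acetone, while the secondary ester next to the carboxyl group cannot ionise, the E-alkene is not protonated by trifluoroacetic acid and C2–H is not acidic under these conditions, so the (R) centre is retained.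

**Compound list**
1 | methyl 2-(3,4-dihydroxyphenyl)acetate | COC(=O)Cc1ccc(O)c(O)c1 | starting material
2 | methyl 2-(2,2-dimethyl-1,3-benzodioxol-5-yl)acetate | COC(=O)Cc1ccc2OC(C)(C)Oc2c1 | intermediate
3 | diisobutylaluminium 2-(2,2-dimethyl-1,3-benzodioxol-5-yl)-1-methoxyethoxide (aluminium hemiacetal, racemic at the hemiacetal carbon, not isolated) | COC(Cc1ccc2OC(C)(C)Oc2c1)O[Al](CC(C)C)CC(C)C | intermediate
4 | 2-(2,2-dimethyl-1,3-benzodioxol-5-yl)acetaldehyde | CC1(C)Oc2ccc(CC=O)cc2O1 | intermediate
5 | (E)-ferulic acid, (E)-3-(4-hydroxy-3-methoxyphenyl)prop-2-enoic acid | COc1cc(/C=C/C(=O)O)ccc1O | starting material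
6 | 4-methoxyphenyl isocyanide | [C-]#[N+]c1ccc(OC)cc1 | starting material
7 | (E)-feruloyl (2R)-3-(2,2-dimethyl-1,3-benzodioxol-5-yl)-2-hydroxy-N-(4-methoxyphenyl)propanimidate (Passerini α-adduct, C=N geometry undefined, not isolated) | O[C@H](Cc1ccc2OC(C)(C)Oc2c1)C(=Nc1ccc(OC)cc1)OC(=O)/C=C/c1ccc(O)c(OC)c1 | intermediate
8 | (2R)-3-(2,2-dimethyl-1,3-benzodioxol-5-yl)-1-(4-methoxyanilino)-1-oxopropan-2-yl (E)-ferulate | COc1cc(/C=C/C(=O)O[C@H](Cc2ccc3OC(C)(C)Oc3c2)C(=O)Nc2ccc(OC)cc2)ccc1O | intermediate
9 | N-Boc, phenol-O-Boc derivative of 8, (2R) (not isolated) | COc1cc(/C=C/C(=O)O[C@H](Cc2ccc3OC(C)(C)Oc3c2)C(=O)N(C(=O)OC(C)(C)C)c2ccc(OC)cc2)ccc1OC(=O)OC(C)(C)C | intermediate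
10 | (2R)-3-(2,2-dimethyl-1,3-benzodioxol-5-yl)-2-[(E)-feruloyloxy]propaneperoxoic acid (not isolated) | COc1cc(/C=C/C(=O)O[C@H](Cc2ccc3OC(C)(C)Oc3c2)C(=O)OO)ccc1O | intermediate
11 | (2R)-3-(2,2-dimethyl-1,3-benzodioxol-5-yl)-2-[(E)-feruloyloxy]propanoic acid | COc1cc(/C=C/C(=O)O[C@H](Cc2ccc3OC(C)(C)Oc3c2)C(=O)O)ccc1O | intermediate
12 | (2R)-3-(3,4-dihydroxyphenyl)-2-[(E)-feruloyloxy]propanoic acid | COc1cc(/C=C/C(=O)O[C@H](Cc2ccc(O)c(O)c2)C(=O)O)ccc1O | target

**Total step count:** 5. **Longest linear sequence:** 5 (1 → 2 → 4 → 8 → 11 → 12).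

**Steps most likely to fail**

Step 3. The uncatalysed background reaction, the poor solubility of 5 and the enolisable aldehyde may all erode the ee, and this aldehyde/acid/isocyanide set is untested. The fallback sets out from 4 (with 5 and 6) and comes back at 8. The three components are combined without catalyst in CH2Cl2 (1 M, rt), a dependable reaction for arylacetaldehydes, to give the racemic anilide F1. This is resolved by preparative supercritical-fluid chromatography on an amylose tris(3,5-dimethylphenylcarbamate) phase, and the (R)-enantiomer is 8. The stereocentre then comes from resolution instead of catalysis.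

Step 4. The risks are loss of the ferulate ester, partial epimerisation at C2, or attack at the Boc carbonyl. The fallback sets out from 9, this time isolated by filtration through silica, and comes back at 12. Aqueous base and peroxide are avoided altogether. The activated imide is transacylated with 2-(trimethylsilyl)ethanol (2 equiv) and K3PO4 (2 equiv) in dry THF at rt to give the 2-(trimethylsilyl)ethyl ester F2. The CF3CO2H/H2O treatment of step 5 then removes the silylethyl ester, the aryl carbonate and the acetonide in one operation to give 12.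

Step 2. The risks are over-reduction and decomposition of the sensitive arylacetaldehyde. The fallback sets out from 2 and comes back at 4. The ester is reduced fully with LiAlH4 (THF, 0 °C) to the storable alcohol 2-(2,2-dimethyl-1,3-benzodioxol-5-yl)ethanol F3. This alcohol is oxidised just before use with Dess–Martin periodinane (1,1,1-triacetoxy-1,1-dihydro-1,2-benziodoxol-3(1H)-one) in CH2Cl2 at 0 °C to give 4.

**Further compounds**
F1 | step 3 | racemic 3-(2,2-dimethyl-1,3-benzodioxol-5-yl)-1-(4-methoxyanilino)-1-oxopropan-2-yl (E)-ferulate | COc1cc(/C=C/C(=O)OC(Cc2ccc3OC(C)(C)Oc3c2)C(=O)Nc2ccc(OC)cc2)ccc1O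
F2 | step 4 | 2-(trimethylsilyl)ethyl (2R)-2-{[(E)-3-(4-tert-butoxycarbonyloxy-3-methoxyphenyl)prop-2-enoyl]oxy}-3-(2,2-dimethyl-1,3-benzodioxol-5-yl)propanoate | COc1cc(/C=C/C(=O)O[C@H](Cc2ccc3OC(C)(C)Oc3c2)C(=O)OCC[Si](C)(C)C)ccc1OC(=O)OC(C)(C)C
F3 | step 2 | 2-(2,2-dimethyl-1,3-benzodioxol-5-yl)ethanol | CC1(C)Oc2ccc(CCO)cc2O1
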